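- 4 questions stand on one flask, and its earlier run is this same flask followed for 120 min, so I count turnovers on its two clocks, the loss of substrate and the loss of target.

- theta: substrate 0.011 M; reagent in the second phase 2 equiv; the very flask that is asked about, followed so far
- flask: substrate 0.011 M; reagent in the second phase 2.00 equiv; time 6.0 h; volume of the second phase over the first 0.50

theta run (percent of the substrate charged)

| time / min | target / % | substrate / % |
|---|---|---|
| 15.0 | 66 | 35 |
| 25.0 | 79 | 16 |
| 40.0 | 84 | 10 |
| 60.0 | 87 | 4 |
| 120 | 82 | 3 |

(readings scatter by 1.5 percentage points)

- percent here means substrate units held: one homo dimer counts as two
- what is said of target includes product in the second phase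
- in the second phase: reagent in the second phase, product in the second phase; everything else is in the first
- charges count per volume of the first phase; a concentration in a rate is the amount of a species over the volume of its own phase; every rate counts per litre of the first phase
- on the list of suspects stand: reagent in the reaction phase <-> reagent in the second phase; substrate + reagent in the reaction phase -> target; target <-> product in the second phase; target -> decomposed product; 2 substrate -> homo dimer; reagent in the reaction phase -> decomposed reagent; substrate <-> dormant form
- the earlier runs hold the two phases in the same ratio of volumes as the flask asked about

* time, not beyond 6.0 h, at which the flask holds most target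
* the amount of target, in percent of the substrate charged, at that time
* earliest time at which at least nineteen twentieths of that best amount are there
* latest time at which they still are

- First the main step: substrate meets reagent in the reaction phase and gives target. I treat the fall of substrate as pseudo-first-order, with k_S = 4.70 /h from the readings at 15.0 min and 25.0 min. In this reckoning target climbs without a peak.

- Then I add target going to decomposed product. The target turnover count n = k_T·t, the number of first-order lifetimes of target passed, uses k_T = 0.0592 /h, read between 60.0 min and 120 min and carrying the scatter of 1.5 percentage points.

- The peak now falls at ln(k_S/k_T)/(k_S−k_T) = 0.943 h, where n = 0.0558, and the top is e^(−n) = 94.6 %.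

- The substrate readings fall from 4 % at 60.0 min to 3 % at 120 min, slower than k_S gives, although 2 equiv of reagent in the second phase were charged. Reagent in the reaction phase going to decomposed reagent is a suspect that can give such a stall, so I name it but put no number on it. The top reading, 87 %, lies 7.6 points below that reckoned top, so I commit to it as the best amount and keep my peak time.

- For the window, a twentieth of substrate remains after 3.00 substrate turnovers, at 0.638 h. A twentieth of target is lost when n has grown by 0.0513 past the peak, at 1.81 h.

- The forecast gives 1.3 h, 87 %, 0.57 h and 2.2 h, noting that “the slow decay makes this time uncertain”. My peak and closing time stand earlier than its values.

- The flask gives its most target at 0.931 h, with 87.2 %; the window opens at 0.490 h and shuts at 1.95 h. The forecast's peak time is later by a factor of 1.40.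

    reagent in the reaction phase ⇌ reagent in the second phase, rate k1*([reagent in the reaction phase] - [reagent in the second phase]/K1) per volume of the first phase (partition coefficient = 0.510, kL = 2.60 /h)
    substrate + reagent in the reaction phase → target (k = 620 /M/h)
    target ⇌ product in the second phase, rate k3*([target] - [product in the second phase]/K3) per volume of the first phase (partition coefficient = 0.190, kL = 13.0 /h)
    target → decomposed product (k = 0.0840 /h)
    2 substrate → homo dimer (k = 0.0460 /M/h)
    reagent in the reaction phase → decomposed reagent (k = 2.20 /h)
    substrate ⇌ dormant form (K = 2.60, k = 0.0620 /h)

- In this flask, target goes from 76.6 % at 3.00 h to 60.9 % at 6.00 h. Over those hours k_T counts 0.178 turnovers, which reckons 64.2 %. The neighbour is this flask read at 25 h: counted from the peak, n = 1.42, which reckons 21.0 % target. That neighbour holds 14.2 % target and 80.6 % decomposed product.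

(The data were generated by integration for substances that don't exist, and the scatter is random.)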